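**Retrosynthetic overview**
1. Target 15 ⇐ selective acetylation of macrocyclic diol 14.
2. 14 ⇐ intramolecular McMurry coupling of keto-enal 13 (C1=C14). One step closes the 14-membered carbocycle and creates the diene on an unprotected diol; the default closure (cross-coupling or metathesis of a protected oxolane fragment) is avoided.
3. 13 ⇐ oxolane diol 11 ⇐ ketone-terminated hydrolytic cascade of bis-epoxide 9, which forms the oxolane and fixes all four stereocentres (C6, C10 retained; C7, C11 inverted).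
4. 9 ⇐ double Shi epoxidation of achiral (E,E,E)-triene ketone 6 ⇐ farnesyl acetate 1 + 3-methylbutan-2-one 4.
5. Ring order: oxolane first (step 5), carbocycle second (step 8).

Assumption: (2E,6E)-farnesyl acetate, 3-methylbutan-2-one and the L-fructose-derived enantiomer of the Shi ketone are bought; atom labels C1–C16 are those of the hexadecane chain of 6 and are kept for every later compound (in the macrocycle C1 is bonded to C14).

**Step 1**
Reactants: 1 (2E,6E)-farnesyl acetate
Product: 2 (2E,6E,10E)-12-hydroxy-3,7,11-trimethyldodeca-2,6,10-trien-1-yl acetate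
Conditions: SeO2 (0.1 equiv), t-BuOOH (70% aq, 3 equiv), salicylic acid (0.1 equiv), CH2Cl2, 0 °C to rt, 24 h
Reagents that add atoms: tert-butyl hydroperoxide, CC(C)(C)OO; selenium dioxide, O=[Se]=O (catalytic oxygen carrier)
Why: Riley allylic oxidation in its catalytic form: ene reaction and [2,3]-sigmatropic shift take place at the most electron-rich terminal alkene and on its (E)-methyl group, giving the (10E)-allylic alcohol while the acetate-deactivated 2,3-alkene is left alone.

**Step 2**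
Reactants: 2 (2E,6E,10E)-12-hydroxy-3,7,11-trimethyldodeca-2,6,10-trien-1-yl acetate
Product: 3 (2E,6E,10E)-12-bromo-3,7,11-trimethyldodeca-2,6,10-trien-1-yl acetate
Conditions: CBr4, PPh3, CH2Cl2, 0 °C
Reagents that add atoms: carbon tetrabromide, BrC(Br)(Br)Br
Why: Appel reaction: the primary allylic alcohol is activated as an alkoxyphosphonium ion and displaced by bromide by SN2 without allylic transposition, and acetate and alkenes are inert.

**Step 3**
Reactants: 3 (2E,6E,10E)-12-bromo-3,7,11-trimethyldodeca-2,6,10-trien-1-yl acetate; 4 3-methylbutan-2-one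
Product: 6 (2E,6E,10E)-3,7,11,15-tetramethyl-14-oxohexadeca-2,6,10-trien-1-yl acetate, via lithium 3-methylbut-1-en-2-olate 5 (not isolated)
Conditions: 4 (3 equiv), LiN(i-Pr)2 (2.9 equiv), THF, −78 °C, 30 min; then 3, DMPU, −78 to −30 °C
Reagents that add atoms: none
Why: Kinetic deprotonation of 4 at its methyl group and SN2 enolate alkylation of the primary allylic bromide, which at low temperature outruns acyl transfer to the acetate; the three (E)-alkenes are untouched.

**Step 4**
Reactants: 6 (2E,6E,10E)-3,7,11,15-tetramethyl-14-oxohexadeca-2,6,10-trien-1-yl acetate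
Product: 9 (2E,6S,7S,10S,11S)-6,7:10,11-diepoxy-3,7,11,15-tetramethyl-14-oxohexadec-2-en-1-yl acetate, via 6,7-monoepoxide 7 (not isolated), via 10,11-monoepoxide 8 (not isolated)
Conditions: L-fructose-derived Shi ketone (0.6 equiv), KHSO5 (as 2KHSO5·KHSO4·K2SO4, 3 equiv), K2CO3, Bu4NHSO4 (cat.), MeCN–CH2(OMe)2 / aq. Na2B4O7 buffer (pH 10.5), 0 °C, 3 h
Reagents that add atoms: potassium peroxymonosulfate, [K+].[O-]S(=O)(=O)OO
Why: Shi asymmetric epoxidation: the chiral dioxirane attacks the two electron-rich trisubstituted (E)-alkenes through a spiro transition state, the L-ketone giving the S,S epoxide at each (mirror image of the R,R sense of the D-ketone), while the 2,3-alkene is deactivated by its allylic acetate.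

**Step 5**
Reactants: 9 (2E,6S,7S,10S,11S)-6,7:10,11-diepoxy-3,7,11,15-tetramethyl-14-oxohexadec-2-en-1-yl acetate
Product: 11 (2E,6S,7R,10S,11R)-7,10-epoxy-6,11-dihydroxy-3,7,11,15-tetramethyl-14-oxohexadec-2-en-1-yl acetate, via epoxy diol 10 (not isolated)
Conditions: HClO4 (0.1 equiv), THF–H2O 5:1, 0 °C to rt
Reagents that add atoms: water, O
Why: Acid-triggered epoxide-opening cascade: the C14 ketone oxygen (5-exo, anchimeric assistance, hemiketal hydrolysed in situ) or water opens the 10,11-epoxide at tertiary C11 with inversion, and the freed C10 hydroxyl opens the 6,7-epoxide 5-exo at tertiary C7 with inversion, so C6 and C10 keep and C7 and C11 invert their configurations, giving the cis-2,5-disubstituted oxolane (6S,7R,10S,11R).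

**Step 6**
Reactants: 11 (2E,6S,7R,10S,11R)-7,10-epoxy-6,11-dihydroxy-3,7,11,15-tetramethyl-14-oxohexadec-2-en-1-yl acetate
Product: 12 (2E,6S,7R,10S,11R)-7,10-epoxy-1,6,11-trihydroxy-3,7,11,15-tetramethylhexadec-2-en-14-one
Conditions: K2CO3 (0.3 equiv), MeOH, 0 °C to rt
Reagents that add atoms: none
Why: Carbonate-catalysed transesterification (Zemplén-type methanolysis) removes the primary allylic acetate without touching the ketone, the oxolane or the carbinol stereocentres.

**Step 7**
Reactants: 12 (2E,6S,7R,10S,11R)-7,10-epoxy-1,6,11-trihydroxy-3,7,11,15-tetramethylhexadec-2-en-14-one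
Product: 13 (2E,6S,7R,10S,11R)-7,10-epoxy-6,11-dihydroxy-3,7,11,15-tetramethyl-14-oxohexadec-2-enal
Conditions: activated MnO2 (20 equiv), CH2Cl2, rt
Reagents that add atoms: none
Why: MnO2 allylic oxidation converts only the allylic primary alcohol into the (E)-enal; the saturated secondary and tertiary alcohols do not react.

**Step 8**
Reactants: 13 (2E,6S,7R,10S,11R)-7,10-epoxy-6,11-dihydroxy-3,7,11,15-tetramethyl-14-oxohexadec-2-enal
Product: 14 (1R,2S,5E,7E,11R,12S)-1,5,11-trimethyl-8-(propan-2-yl)-15-oxabicyclo[10.2.1]pentadeca-5,7-diene-2,11-diol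
Conditions: TiCl3(DME)1.5 (15 equiv), Zn–Cu couple (45 equiv), DME, reflux 4 h; then 13 by syringe pump over 36 h (final 2 mM), reflux 6 h
Reagents that add atoms: none
Why: Intramolecular McMurry coupling: low-valent titanium joins aldehyde C1 and ketone C14 reductively and removes both oxygens under high dilution, closing the 14-membered ring and giving the C14=C1 alkene with the ring CH2 (C13) cis to C2 and isopropyl trans (less allylic strain, as in related cembrene-type closures), while alcohols and the ether are tolerated and no stereocentre is touched.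

**Step 9**
Reactants: 14 (1R,2S,5E,7E,11R,12S)-1,5,11-trimethyl-8-(propan-2-yl)-15-oxabicyclo[10.2.1]pentadeca-5,7-diene-2,11-diol
Product: 15 (1R,2S,5E,7E,11R,12S)-11-hydroxy-1,5,11-trimethyl-8-(propan-2-yl)-15-oxabicyclo[10.2.1]pentadeca-5,7-dien-2-yl acetate
Conditions: Ac2O (1.5 equiv), pyridine, DMAP (0.1 equiv), CH2Cl2, 0 °C to rt
Reagents that add atoms: acetic anhydride, CC(=O)OC(C)=O
Why: DMAP-catalysed acylation (Steglich-type acetylation) esterifies the secondary C6 alcohol, and the tertiary C11 alcohol is too hindered to react under these conditions.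

**Compound list**
1 | (2E,6E)-3,7,11-trimethyldodeca-2,6,10-trien-1-yl acetate ((E,E)-farnesyl acetate) | CC(=O)OC/C=C(\C)CC/C=C(\C)CCC=C(C)C | starting material
2 | (2E,6E,10E)-12-hydroxy-3,7,11-trimethyldodeca-2,6,10-trien-1-yl acetate | CC(=O)OC/C=C(\C)CC/C=C(\C)CC/C=C(\C)CO | intermediate
3 | (2E,6E,10E)-12-bromo-3,7,11-trimethyldodeca-2,6,10-trien-1-yl acetate | CC(=O)OC/C=C(\C)CC/C=C(\C)CC/C=C(\C)CBr | intermediate
4 | 3-methylbutan-2-one | CC(=O)C(C)C | starting material
5 | lithium 3-methylbut-1-en-2-olate | C=C(O[Li])C(C)C | intermediate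
6 | (2E,6E,10E)-3,7,11,15-tetramethyl-14-oxohexadeca-2,6,10-trien-1-yl acetate | CC(=O)OC/C=C(\C)CC/C=C(\C)CC/C=C(\C)CCC(=O)C(C)C | intermediate
7 | (2E,6S,7S,10E)-6,7-epoxy-3,7,11,15-tetramethyl-14-oxohexadeca-2,10-dien-1-yl acetate | CC(=O)OC/C=C(\C)CC[C@@H]1O[C@@]1(C)CC/C=C(\C)CCC(=O)C(C)C | intermediate
8 | (2E,6E,10S,11S)-10,11-epoxy-3,7,11,15-tetramethyl-14-oxohexadeca-2,6-dien-1-yl acetate | CC(=O)OC/C=C(\C)CC/C=C(\C)CC[C@@H]1O[C@@]1(C)CCC(=O)C(C)C | intermediate
9 | (2E,6S,7S,10S,11S)-6,7:10,11-diepoxy-3,7,11,15-tetramethyl-14-oxohexadec-2-en-1-yl acetate | CC(=O)OC/C=C(\C)CC[C@@H]1O[C@@]1(C)CC[C@@H]2O[C@@]2(C)CCC(=O)C(C)C | intermediate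
10 | (2E,6S,7S,10S,11R)-6,7-epoxy-10,11-dihydroxy-3,7,11,15-tetramethyl-14-oxohexadec-2-en-1-yl acetate | CC(=O)OC/C=C(\C)CC[C@@H]1O[C@@]1(C)CC[C@H](O)[C@](C)(O)CCC(=O)C(C)C | intermediate
11 | (2E,6S,7R,10S,11R)-7,10-epoxy-6,11-dihydroxy-3,7,11,15-tetramethyl-14-oxohexadec-2-en-1-yl acetate (cis-2,5-disubstituted oxolane) | CC(=O)OC/C=C(\C)CC[C@H](O)[C@@]1(C)CC[C@H](O1)[C@](C)(O)CCC(=O)C(C)C | intermediate
12 | (2E,6S,7R,10S,11R)-7,10-epoxy-1,6,11-trihydroxy-3,7,11,15-tetramethylhexadec-2-en-14-one | OC/C=C(\C)CC[C@H](O)[C@@]1(C)CC[C@H](O1)[C@](C)(O)CCC(=O)C(C)C | intermediate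
13 | (2E,6S,7R,10S,11R)-7,10-epoxy-6,11-dihydroxy-3,7,11,15-tetramethyl-14-oxohexadec-2-enal | O=C/C=C(\C)CC[C@H](O)[C@@]1(C)CC[C@H](O1)[C@](C)(O)CCC(=O)C(C)C | intermediate
14 | (1R,2S,5E,7E,11R,12S)-1,5,11-trimethyl-8-(propan-2-yl)-15-oxabicyclo[10.2.1]pentadeca-5,7-diene-2,11-diol | O[C@H]1CC/C(C)=C/C=C(/C(C)C)CC[C@@](C)(O)[C@@H]2CC[C@@]1(C)O2 | intermediate
15 | (1R,2S,5E,7E,11R,12S)-11-hydroxy-1,5,11-trimethyl-8-(propan-2-yl)-15-oxabicyclo[10.2.1]pentadeca-5,7-dien-2-yl acetate | CC(=O)O[C@H]1CC/C(C)=C/C=C(/C(C)C)CC[C@@](C)(O)[C@@H]2CC[C@@]1(C)O2 | target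

**Total step count:** 9. **Longest linear sequence:** 9 steps (1 → 15).

**Steps most likely to fail**

Step 8 (McMurry closure on the free diol). The risks are oligomerisation, consumption of titanium by the two hydroxyls, oxa-Michael addition of the C6 hydroxyl to the enal, and partial E/Z scrambling of the C2=C3 or C14=C1 alkene. The fallback gives up the unprotected closure; it sets out from 13 and comes back at 14. Both hydroxyls of 13 are silylated (TESOTf, 2,6-lutidine, CH2Cl2, −78 °C) to the bis(triethylsilyl) keto-enal F1. F1 is closed with TiCl3(DME)1.5/Zn–Cu in refluxing DME under high dilution to the macrocyclic bis(triethylsilyl) ether F2. Tetrabutylammonium fluoride in THF then frees both hydroxyls and gives 14.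

Step 5 (hydrolytic cascade). The risks are direct hydration of the 6,7-epoxide before it is opened from C10, which reverses the direction of the cascade and gives diastereomeric oxolanes or oxanes, and trapping of the ketone as a bicyclic ketal. The fallback replaces water and the ketone by an ester terminator under anhydrous Lewis acid and installs the isopropyl ketone afterwards; it sets out from 3 and comes back at 12. Bromide 3 is alkylated with the lithium enolate of tert-butyl acetate (LiN(i-Pr)2, THF, −78 °C) to the tert-butyl ester triene F3. The same Shi epoxidation gives the bis-epoxide ester F4. BF3·OEt2 in CH2Cl2 at −78 °C runs the cascade without water: the ester carbonyl closes onto C11 with loss of 2-methylpropene and the C10 oxygen closes onto C7, giving the hydroxy lactone acetate F5. K2CO3 in MeOH removes the acetate to give the lactone diol F6. i-PrLi (3.3 equiv, THF, −78 °C) adds once to the lactone and delivers 12.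

Step 3 (hard enolate next to an acetate). The risks are acyl transfer to the enolate, polyalkylation and enolate equilibration. The fallback uses a soft, doubly stabilised enolate and a separate decarboxylation; it sets out from 3 and comes back at 6. Bromide 3 is alkylated with the sodium enolate of methyl 4-methyl-3-oxopentanoate (NaH, THF, 0 °C to rt) to the β-keto ester F7. F7 is demethoxycarbonylated under Krapcho conditions (LiCl, wet DMSO, 130 °C), which leave the unactivated acetate alone, to give 6.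

**Further compounds**
F1 | step 8 | (2E,6S,7R,10S,11R)-7,10-epoxy-3,7,11,15-tetramethyl-14-oxo-6,11-bis(triethylsilyloxy)hexadec-2-enal | O=C/C=C(\C)CC[C@H](O[Si](CC)(CC)CC)[C@@]1(C)CC[C@H](O1)[C@](C)(O[Si](CC)(CC)CC)CCC(=O)C(C)C
F2 | step 8 | (1R,2S,5E,7E,11R,12S)-1,5,11-trimethyl-8-(propan-2-yl)-2,11-bis(triethylsilyloxy)-15-oxabicyclo[10.2.1]pentadeca-5,7-diene | CC[Si](CC)(CC)O[C@H]1CC/C(C)=C/C=C(/C(C)C)CC[C@@](C)(O[Si](CC)(CC)CC)[C@@H]2CC[C@@]1(C)O2
F3 | step 5 | tert-butyl (4E,8E,12E)-14-acetoxy-4,8,12-trimethyltetradeca-4,8,12-trienoate | CC(=O)OC/C=C(\C)CC/C=C(\C)CC/C=C(\C)CCC(=O)OC(C)(C)C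
F4 | step 5 | tert-butyl (4S,5S,8S,9S,12E)-14-acetoxy-4,5:8,9-diepoxy-4,8,12-trimethyltetradec-12-enoate | CC(=O)OC/C=C(\C)CC[C@@H]1O[C@@]1(C)CC[C@@H]2O[C@@]2(C)CCC(=O)OC(C)(C)C
F5 | step 5 | (2E,6S)-6-hydroxy-3-methyl-6-[(2R,5S)-2-methyl-5-[(2R)-2-methyl-5-oxooxolan-2-yl]oxolan-2-yl]hex-2-en-1-yl acetate | CC(=O)OC/C=C(\C)CC[C@H](O)[C@@]1(C)CC[C@H](O1)[C@@]2(C)CCC(=O)O2
F6 | step 5 | (5R)-5-[(2S,5R)-5-[(1S,4E)-1,6-dihydroxy-4-methylhex-4-en-1-yl]-5-methyloxolan-2-yl]-5-methyloxolan-2-one | OC/C=C(\C)CC[C@H](O)[C@@]1(C)CC[C@H](O1)[C@@]2(C)CCC(=O)O2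
F7 | step 3 | methyl 2-[(2E,6E,10E)-12-acetoxy-2,6,10-trimethyldodeca-2,6,10-trien-1-yl]-4-methyl-3-oxopentanoate | CC(=O)OC/C=C(\C)CC/C=C(\C)CC/C=C(\C)CC(C(=O)OC)C(=O)C(C)C
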